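**Plan**

- Cuts: the enol lactone (O–C19=C18, C20=O) goes back to a ring-D-fused furan whose C20–C21 unit sits on C17 and whose oxygen is the C19 oxygen; then C13–C14 and C13–C18 are cut together, then C12–C13, then C8–C14.
- Enabling feature: ring D is a seven-membered carbocycle oxygenated 1,3 at C16 and C19 and fused to ring C at C13–C14. It is therefore a 3,5-dimethoxyphenyl ring (C14, C15, C16, C17, C19, C18) on the quaternary C8 with C13 inserted between C14 and C18.
- Forward: rings A and B come from (+)-sclareolide; the aryl ring is attached to C8; rings C and D close in one carbenoid step; the furan, later oxidised to the butenolide, is annulated last.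
- Stereochemistry: C5, C9, C10 from sclareolide; C8 by α-face capture of the C8 radical; C13 in the ring expansion; C14 by α-face hydrogenation; C16 by hydride delivery to the C16 ketone.

Key step: step 6

Remark on numbering: C1–C10 are the decalin (rings A/B; C4 gem-dimethyl, β-methyls on C8 and C10); ring C is C8–C9–C11–C12–C13–C14; ring D is C13–C14–C15–C16–C17–C19–C18; the lactone/furan oxygen is on C19, C20 is its other neighbour, C21 is bonded to C17. α is the face opposite the C10 methyl.

**Step 1**
Reactants: 1 (+)-sclareolide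
Product: 3 methyl 8α-hydroxy-11-homodriman-12-oate (C9–CH2CO2Me; tertiary 8α-OH; 8β-methyl), via potassium hydroxy-carboxylate 2 (not isolated)
Conditions: KOH, MeOH, reflux; evaporate; MeI, DMF, rt
Reagents that add atoms: potassium hydroxide, [K+].[OH-]; iodomethane, CI
Why: Saponification of the γ-lactone and SN2 O-methylation of the carboxylate trap the open form before it can relactonise; no stereocenter is touched.

**Step 2**
Reactants: 3 methyl 8α-hydroxy-11-homodriman-12-oate
Product: 5 methyl 11-homodrim-8(17)-en-12-oate (exocyclic C8=C17 methylene), via tertiary chlorosulfite 4 (not isolated)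
Conditions: SOCl2, pyridine, CH2Cl2, −78 °C
Reagents that add atoms: thionyl chloride, O=S(Cl)Cl (atoms of intermediate 4 only)
Why: Base-mediated E2-type dehydration through the chlorosulfite; the equatorial 8α leaving group has no anti-periplanar ring hydrogen, so a methyl hydrogen is lost and the exocyclic alkene should predominate.

**Step 3**
Reactants: 5 methyl 11-homodrim-8(17)-en-12-oate; 6 1-iodo-3,5-dimethoxybenzene
Product: 7 methyl 8α-(3,5-dimethoxyphenyl)-11-homodriman-12-oate (aryl equatorial on the α-face of C8; 8β-methyl)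
Conditions: Fe(dpm)3 (cat.), NiBr2·diglyme (cat.), PhSiH2(Oi-Pr), Mn, MnO2, NMP/ClCH2CH2Cl, 40 °C
Reagents that add atoms: none
Why: Markovnikov hydrogen-atom transfer from an iron hydride to the 1,1-disubstituted alkene gives the tertiary C8 radical, which an arylnickel species captures and reductively eliminates (iron/nickel dual-catalytic hydroarylation); nickel approaches C8 from the α-face, anti to the axial C10 methyl, so the aryl group becomes equatorial and the new methyl axial β.

**Step 4**
Reactants: 7 methyl 8α-(3,5-dimethoxyphenyl)-11-homodriman-12-oate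
Product: 8 8α-(3,5-dimethoxyphenyl)-11-homodriman-12-oic acid
Conditions: LiOH, THF/MeOH/H2O, 60 °C; HCl work-up
Reagents that add atoms: lithium hydroxide, [Li+].[OH-]
Why: Ester saponification (acyl–oxygen cleavage); aryl methyl ethers and all stereocenters are inert.

**Step 5**
Reactants: 8 8α-(3,5-dimethoxyphenyl)-11-homodriman-12-oic acid; 9 (trimethylsilyl)diazomethane
Product: 11 C8-(3,5-dimethoxyphenyl) homodrimanyl diazomethyl ketone (C12=O, C13=N2), via mixed carbonic anhydride 10 (not isolated)
Conditions: i-BuOCOCl, N-methylmorpholine, THF, −15 °C; then TMSCHN2, MeCN, 0 °C to rt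
Reagents that add atoms: isobutyl chloroformate, CC(C)COC(=O)Cl (carbonate part of intermediate 10 only)
Why: C-acylation of the diazoalkane by the mixed anhydride with loss of the silyl group (Arndt–Eistert-type diazoketone synthesis); the mixed anhydride is preferred to an acid chloride so that the electron-rich arene is not acylated intramolecularly.

**Step 6**
Reactants: 11 C8-(3,5-dimethoxyphenyl) homodrimanyl diazomethyl ketone
Product: 13 tetracyclic 16,19-dimethoxy-14,16,18-trien-12-one (cycloheptatriene ring D; 13β-H), via norcaradiene ketone 12 (not isolated)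
Conditions: Rh2(OAc)4 (1 mol %), CH2Cl2, reflux, slow addition of 11
Reagents that add atoms: none
Why: Loss of N2 gives an electrophilic rhodium carbenoid at C13 that adds across the ipso–ortho bond C14–C18 of the C8 aryl ring, and norcaradiene 12 opens by disrotatory 6π electrocyclic cleavage of C14–C18 to the cycloheptatriene (intramolecular Büchner reaction of an aryl-tethered α-diazoketone, known for five-membered and, less often, six-membered tethers). Ring C (C8–C9–C11–C12–C13–C14) closes as a six-membered ring in the [2+1] cycloaddition, the equatorial aryl group and the equatorial C9 side chain being held gauche on the decalin, and ring D arises by one-carbon expansion of the benzene ring. C13 is the only new stereocenter: in the chair-like closure the cyclopropane carbon C18 takes the α-face, anti to the axial C8 methyl, which leaves H-13 β, and this should also be the more stable epimer. The step needs arene cyclopropanation to win over C–H insertion and over electrophilic aromatic substitution: the carbons a five-membered insertion would reach (C8, C10) are quaternary, and a carboxylate catalyst under acid-free conditions favours the concerted cycloaddition. The arene is symmetric, so either ortho bond gives the same product with the methoxy groups on C16 and C19.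

**Step 7**
Reactants: 13 tetracyclic 16,19-dimethoxy-14,16,18-trien-12-one
Product: 15 16,19-dimethoxy-11,14,16,18-tetraen-12-yl triflate, via potassium enolate 14 (not isolated)
Conditions: KN(SiMe3)2, THF, −78 °C; PhNTf2, −78 to 0 °C
Reagents that add atoms: N-phenylbis(trifluoromethanesulfonimide), O=S(=O)(N(c1ccccc1)S(=O)(=O)C(F)(F)F)C(F)(F)F; KN(SiMe3)2, C[Si](C)(C)[N-][Si](C)(C)C.[K+] (potassium of intermediate 14 only)
Why: Kinetic deprotonation at the C11 methylene (the C13 methine is hindered and its enolate would be a cross-conjugated heptafulvene) and O-sulfonylation give the enol triflate; this removes the C12 carbonyl before acid is used, since the cyclopropyl-ketone form of 13 could otherwise reopen to an aromatic ketone, and it prepares C12 for reductive removal.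

**Step 8**
Reactants: 15 16,19-dimethoxy-11,14,16,18-tetraen-12-yl triflate
Product: 16 16-methoxy-19-oxo-11,14,16-trien-12-yl triflate (vinylogous ester; C18 now CH2)
Conditions: TsOH·H2O (cat.), MeOH, rt
Reagents that add atoms: water, O
Why: Protonation at C18 gives the 1,3-dimethoxypentadienyl cation, and reversible addition of water or methanol with loss of methanol takes the bis(enol ether) to a vinylogous ester (partial hydrolysis as for Birch-derived 1,3-dimethoxydienes); under these equilibrating conditions the carbonyl is expected to settle on C19, where C14=C15–C16(OMe)=C17–C19=O is linearly conjugated, and any cross-conjugated regioisomer can be returned to the same conditions.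

**Step 9**
Reactants: 16 16-methoxy-19-oxo-11,14,16-trien-12-yl triflate
Product: 17 16-methoxy-16-en-19-one (13β-H, 14α-H; C11, C12, C15 are CH2)
Conditions: H2 (3 atm), PtO2, NaHCO3, EtOAc, rt
Reagents that add atoms: none
Why: Heterogeneous hydrogenation adds to the trisubstituted C14=C15 bond from the α-face, opposite the axial C8 methyl, which sets H-14 α and the trans C/D fusion, and the same catalyst hydrogenolyses and saturates the enol triflate (enol-triflate hydrogenation over platinum, chosen to limit alkene migration through C13); the push–pull C16=C17 bond is left.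

**Step 10**
Reactants: 17 16-methoxy-16-en-19-one
Product: 18 17-iodo-16-methoxy-16-en-19-one
Conditions: NIS, MeCN, rt
Reagents that add atoms: N-iodosuccinimide, O=C1CCC(=O)N1I
Why: Electrophilic α-iodination of a β-alkoxy enone at its nucleophilic α-carbon C17, the only enol-ether-type carbon in the molecule.

**Step 11**
Reactants: 18 17-iodo-16-methoxy-16-en-19-one; 19 (E)-2-(2-ethoxyvinyl)-4,4,5,5-tetramethyl-1,3,2-dioxaborolane
Product: 21 ring-D-fused furan C16 ketone (furan O between C19 and C20; C20H=C21H–C17; C17=C19), via ethoxyvinyl enone 20 (not isolated)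
Conditions: Pd(PPh3)4 (cat.), K3PO4, dioxane/H2O, 80 °C; then TsOH·H2O, THF, 40 °C
Reagents that add atoms: water, O
Why: Suzuki–Miyaura coupling of the α-iodoenone installs C21–C20, and acid then protonates the enol ether at C21 so that the vinylogous-ester carbonyl oxygen on C19 closes onto C20 (five-membered, Paal–Knorr-type cyclodehydration); loss of ethanol and hydrolysis of the C16 oxocarbenium give the furan with its oxygen on C19 and the ketone on C16, so the regiochemistry of step 8 is carried over.

**Step 12**
Reactants: 21 ring-D-fused furan C16 ketone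
Product: 22 16α-hydroxy furan (H-16 β)
Conditions: LiBH(s-Bu)3, THF, −78 °C
Reagents that add atoms: none
Why: 1,2-Reduction of the furyl ketone by a bulky trialkylborohydride; equatorial attack from the β-face, avoiding the axial H-14 on the α-face, is expected to give the pseudo-axial 16α-alcohol.

**Step 13**
Reactants: 22 16α-hydroxy furan
Product: 23 16α-acetoxy furan
Conditions: Ac2O, pyridine, DMAP (cat.), CH2Cl2, 0 °C to rt
Reagents that add atoms: acetic anhydride, CC(=O)OC(C)=O
Why: Nucleophile-catalysed O-acylation with retention at C16; basic conditions protect the acid-labile furylic C–O bond.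

**Step 14**
Reactants: 23 16α-acetoxy furan
Product: 25 16α-acetoxy-19-hydroxy-17(21)-en-20,19-olide (γ-hydroxybutenolide; C19 epimers), via furan endoperoxide 24 (not isolated)
Conditions: O2, hν (visible), rose bengal, i-Pr2NEt, CH2Cl2, −78 °C
Reagents that add atoms: dioxygen, O=O
Why: [4+2] addition of singlet oxygen across C19/C20 of the furan and base-induced Kornblum–DeLaMare fragmentation at the only α-C–H (C20) give the C20 carbonyl and the C19 hemiketal hydroxyl; both C19 epimers converge in the next step.

**Step 15**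
Reactants: 25 16α-acetoxy-19-hydroxy-17(21)-en-20,19-olide
Product: 26 CNP0193439.1 (16α-acetoxy-17(21),18-dien-20,19-olide)
Conditions: TFA (cat.), CH2Cl2, 0 °C to rt
Reagents that add atoms: none
Why: Acid-catalysed dehydration of the γ-hydroxybutenolide through the acyloxocarbenium ion; C18 carries the only hydrogens next to C19, so the C19=C18 enol lactone is the only possible alkene, and the acetate prevents translactonisation onto O-16.

**Compound list**

1 | (+)-sclareolide | O=C2C[C@H]1[C@@](O2)(C)CC[C@H]3C(C)(C)CCC[C@]13C | starting material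
2 | potassium 8α-hydroxy-11-homodriman-12-oate | [K+].[O-]C(=O)C[C@H]1[C@@](O)(C)CC[C@H]2C(C)(C)CCC[C@]12C | intermediate (not isolated)
3 | methyl 8α-hydroxy-11-homodriman-12-oate | COC(=O)C[C@H]1[C@@](O)(C)CC[C@H]2C(C)(C)CCC[C@]12C | intermediate
4 | tertiary chlorosulfite of 3 | COC(=O)C[C@H]1[C@@](OS(Cl)=O)(C)CC[C@H]2C(C)(C)CCC[C@]12C | intermediate (not isolated)
5 | methyl 11-homodrim-8(17)-en-12-oate | COC(=O)C[C@H]1C(=C)CC[C@H]2C(C)(C)CCC[C@]12C | intermediate
6 | 1-iodo-3,5-dimethoxybenzene | COc1cc(I)cc(OC)c1 | starting material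
7 | methyl 8α-(3,5-dimethoxyphenyl)-11-homodriman-12-oate | COC(=O)C[C@H]1[C@@](c2cc(OC)cc(OC)c2)(C)CC[C@H]2C(C)(C)CCC[C@]12C | intermediate
8 | 8α-(3,5-dimethoxyphenyl)-11-homodriman-12-oic acid | OC(=O)C[C@H]1[C@@](c2cc(OC)cc(OC)c2)(C)CC[C@H]2C(C)(C)CCC[C@]12C | intermediate
9 | (trimethylsilyl)diazomethane | C[Si](C)(C)C=[N+]=[N-] | starting material
10 | isobutyl mixed carbonic anhydride of 8 | CC(C)COC(=O)OC(=O)C[C@H]1[C@@](c2cc(OC)cc(OC)c2)(C)CC[C@H]2C(C)(C)CCC[C@]12C | intermediate (not isolated)
11 | C8-(3,5-dimethoxyphenyl) homodrimanyl diazomethyl ketone | [N-]=[N+]=CC(=O)C[C@H]1[C@@](c2cc(OC)cc(OC)c2)(C)CC[C@H]2C(C)(C)CCC[C@]12C | intermediate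
12 | norcaradiene ketone (cyclopropane C13–C14–C18) | COC1=C[C@]23[C@H](C(OC)=C1)[C@H]2C(=O)C[C@H]4[C@@]3(C)CC[C@H]5C(C)(C)CCC[C@]45C | intermediate (not isolated)
13 | tetracyclic 16,19-dimethoxy-14,16,18-trien-12-one | COC1=CC(OC)=C[C@H]2C(=O)C[C@H]3[C@@](C)(CC[C@H]4C(C)(C)CCC[C@]34C)C2=C1 | intermediate
14 | potassium C11-enolate of 13 | COC1=CC(OC)=C[C@H]2C([O-])=C[C@H]3[C@@](C)(CC[C@H]4C(C)(C)CCC[C@]34C)C2=C1.[K+] | intermediate (not isolated)
15 | 16,19-dimethoxy-11,14,16,18-tetraen-12-yl triflate | COC1=CC(OC)=C[C@H]2C(OS(=O)(=O)C(F)(F)F)=C[C@H]3[C@@](C)(CC[C@H]4C(C)(C)CCC[C@]34C)C2=C1 | intermediate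
16 | 16-methoxy-19-oxo-11,14,16-trien-12-yl triflate | COC1=CC(=O)C[C@H]2C(OS(=O)(=O)C(F)(F)F)=C[C@H]3[C@@](C)(CC[C@H]4C(C)(C)CCC[C@]34C)C2=C1 | intermediate
17 | 16-methoxy-16-en-19-one (13β-H, 14α-H) | COC1=CC(=O)C[C@H]2CC[C@H]3[C@@](C)(CC[C@H]4C(C)(C)CCC[C@]34C)[C@@H]2C1 | intermediate
18 | 17-iodo-16-methoxy-16-en-19-one | COC1=C(I)C(=O)C[C@H]2CC[C@H]3[C@@](C)(CC[C@H]4C(C)(C)CCC[C@]34C)[C@@H]2C1 | intermediate
19 | (E)-2-(2-ethoxyvinyl)-4,4,5,5-tetramethyl-1,3,2-dioxaborolane | CCO/C=C/B1OC(C)(C)C(C)(C)O1 | starting material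
20 | 17-[(E)-2-ethoxyvinyl]-16-methoxy-16-en-19-one | COC1=C(/C=C/OCC)C(=O)C[C@H]2CC[C@H]3[C@@](C)(CC[C@H]4C(C)(C)CCC[C@]34C)[C@@H]2C1 | intermediate (not isolated)
21 | ring-D-fused furan C16 ketone | O=C1c2ccoc2C[C@H]3CC[C@H]4[C@@](C)(CC[C@H]5C(C)(C)CCC[C@]45C)[C@@H]3C1 | intermediate
22 | 16α-hydroxy furan | O[C@H]1c2ccoc2C[C@H]3CC[C@H]4[C@@](C)(CC[C@H]5C(C)(C)CCC[C@]45C)[C@@H]3C1 | intermediate
23 | 16α-acetoxy furan | CC(=O)O[C@H]1c2ccoc2C[C@H]3CC[C@H]4[C@@](C)(CC[C@H]5C(C)(C)CCC[C@]45C)[C@@H]3C1 | intermediate
24 | C19,C20-endoperoxide of 23 | CC(=O)O[C@H]1C2=CC3OOC2(O3)C[C@H]4CC[C@H]5[C@@](C)(CC[C@H]6C(C)(C)CCC[C@]56C)[C@@H]4C1 | intermediate (not isolated)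
25 | 16α-acetoxy-19-hydroxy-17(21)-en-20,19-olide (C19 epimers) | CC(=O)O[C@H]1C2=CC(=O)OC2(O)C[C@H]3CC[C@H]4[C@@](C)(CC[C@H]5C(C)(C)CCC[C@]45C)[C@@H]3C1 | intermediate
26 | CNP0193439.1 | CC(=O)O[C@@H]1C[C@@H]2[C@@H](C=C3OC(=O)C=C31)CC[C@H]1[C@@]2(C)CC[C@H]2C(C)(C)CCC[C@]12C | target

**Step count**

Total: 15 steps. Longest linear sequence: 15 steps (1 to 26); 6, 9 and 19 are purchased.

**Steps most likely to fail**

Step 8. The equilibrium between the two vinylogous esters may show too small a bias, so that the carbonyl does not settle cleanly on C19 and the regiochemical information needed for the furan is diluted. The fallback sets out from 15 and comes back at 21. Both enol ethers of 15 are hydrolysed with aqueous HCl in THF to the 14-ene-16,19-dione 12-triflate F1. Hydrogenation over PtO2 with NaHCO3, as in step 9, gives the saturated 16,19-dione F2. A Feist–Benary annulation with chloroacetaldehyde (aqueous NaHCO3, then acid) closes the furan in one operation and gives furyl ketone 21 together with its regioisomer, the furan-on-C16 C19 ketone F3, which are separated. Regiocontrol is given up for a statistical annulation, but steps 8, 10 and 11 are replaced.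

Step 6. The zwitterionic pathway (carbenoid attack at C18 followed by proton transfer, or acid-induced reopening of the norcaradiene) may re-aromatise ring D and give a ring-fused aryl ketone, because both ortho carbons are activated by two methoxy groups. The fallback sets out from 8 and comes back at 16; it makes the arene less basic by exchanging the ether donors for acyloxy groups.
- BBr3 in CH2Cl2 demethylates 8 to the resorcinol acid F4.
- Pivaloyl chloride and pyridine, with aqueous NaHCO3 work-up, give the bis-pivalate acid F5.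
- The sequence of steps 5 to 7 then follows: the mixed carbonic anhydride F6 with 9 gives the diazoketone F7.
- Rh2(OAc)4 gives, through the norcaradiene F8, the 16,19-bis(pivaloyloxy)trienone F9.
- KN(SiMe3)2 and PhNTf2 give, through the potassium enolate F10, the enol triflate F11.
- Acid methanolysis (TsOH, MeOH) of the two enol pivalates then delivers vinylogous ester 16.

Step 3. Hydrogen-atom transfer to the hindered exocyclic alkene may be outrun by alkene isomerisation or simple reduction, and capture of the congested tertiary radical by nickel may be slow. The fallback sets out from 5 and comes back at 7. Markovnikov addition of HBr (HBr in AcOH) gives the tertiary C8 bromide F12 (either C8 epimer). F12 is coupled with 6 in a nickel-catalysed reductive cross-electrophile arylation of a tertiary alkyl halide (Ni(acac)2, a pyridine-type ligand, MgCl2, Zn, DMA). The C8 radical then arises by halogen abstraction instead of hydrogen-atom transfer, and the same α-face capture is expected.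

**Further compounds**

F1 | step 8 | 16,19-dioxo-11,14-dien-12-yl triflate | O=C1CC(=O)C[C@H]2C(OS(=O)(=O)C(F)(F)F)=C[C@H]3[C@@](C)(CC[C@H]4C(C)(C)CCC[C@]34C)C2=C1
F2 | step 8 | saturated 16,19-dione (13β-H, 14α-H) | O=C1CC(=O)C[C@H]2CC[C@H]3[C@@](C)(CC[C@H]4C(C)(C)CCC[C@]34C)[C@@H]2C1
F3 | step 8 | regioisomeric furan (O on C16) C19 ketone | O=C1C[C@H]2CC[C@H]3[C@@](C)(CC[C@H]4C(C)(C)CCC[C@]34C)[C@@H]2Cc2occc12
F4 | step 6 | 8α-(3,5-dihydroxyphenyl)-11-homodriman-12-oic acid | OC(=O)C[C@H]1[C@@](c2cc(O)cc(O)c2)(C)CC[C@H]2C(C)(C)CCC[C@]12C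
F5 | step 6 | 8α-[3,5-bis(pivaloyloxy)phenyl]-11-homodriman-12-oic acid | OC(=O)C[C@H]1[C@@](c2cc(OC(=O)C(C)(C)C)cc(OC(=O)C(C)(C)C)c2)(C)CC[C@H]2C(C)(C)CCC[C@]12C
F6 | step 6 | isobutyl mixed carbonic anhydride of F5 | CC(C)COC(=O)OC(=O)C[C@H]1[C@@](c2cc(OC(=O)C(C)(C)C)cc(OC(=O)C(C)(C)C)c2)(C)CC[C@H]2C(C)(C)CCC[C@]12C
F7 | step 6 | bis(pivaloyloxy)aryl diazomethyl ketone | [N-]=[N+]=CC(=O)C[C@H]1[C@@](c2cc(OC(=O)C(C)(C)C)cc(OC(=O)C(C)(C)C)c2)(C)CC[C@H]2C(C)(C)CCC[C@]12C
F8 | step 6 | bis(pivaloyloxy) norcaradiene ketone | CC(C)(C)C(=O)OC1=C[C@]23[C@H](C(OC(=O)C(C)(C)C)=C1)[C@H]2C(=O)C[C@H]4[C@@]3(C)CC[C@H]5C(C)(C)CCC[C@]45C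
F9 | step 6 | 16,19-bis(pivaloyloxy)-14,16,18-trien-12-one | CC(C)(C)C(=O)OC1=CC(OC(=O)C(C)(C)C)=C[C@H]2C(=O)C[C@H]3[C@@](C)(CC[C@H]4C(C)(C)CCC[C@]34C)C2=C1
F10 | step 6 | potassium C11-enolate of F9 | CC(C)(C)C(=O)OC1=CC(OC(=O)C(C)(C)C)=C[C@H]2C([O-])=C[C@H]3[C@@](C)(CC[C@H]4C(C)(C)CCC[C@]34C)C2=C1.[K+]
F11 | step 6 | 16,19-bis(pivaloyloxy)-11,14,16,18-tetraen-12-yl triflate | CC(C)(C)C(=O)OC1=CC(OC(=O)C(C)(C)C)=C[C@H]2C(OS(=O)(=O)C(F)(F)F)=C[C@H]3[C@@](C)(CC[C@H]4C(C)(C)CCC[C@]34C)C2=C1
F12 | step 3 | methyl 8-bromo-11-homodriman-12-oate | COC(=O)C[C@H]1C(C)(Br)CC[C@H]2C(C)(C)CCC[C@]12C
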